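**Retrosynthetic overview**
- Aryl ether O–C1' (formed first in the forward direction): isofraxidin 1, which brings both coumarin rings intact, plus geranyl bromide 2 gives geranyl ether 3.
- C7'–OH bond with shift of the 6',7'-alkene to 5',6'-(E): 3 goes through β-hydroxy selenide 4 to hydroxy diene 5; the oxygen comes from water.
- The two oxirane C–O bonds: 5 goes to target 6 by catalyst-controlled epoxidation of the 2',3'-alkene, which sets both stereocenters at once.
- Ring order: the benzene and pyranone rings are bought with 1; the oxirane is the only ring made and it is made last.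

Assumption: isofraxidin, geranyl bromide and the D-fructose-derived ketone catalyst are bought; locants 1'–8' count the C10 side chain from the ether CH2.

**Step 1**
Reactants: 1 isofraxidin (7-hydroxy-6,8-dimethoxy-2H-chromen-2-one); 2 geranyl bromide ((2E)-1-bromo-3,7-dimethylocta-2,6-diene)
Product: 3 7-{[(2E)-3,7-dimethylocta-2,6-dien-1-yl]oxy}-6,8-dimethoxy-2H-chromen-2-one
Conditions: K2CO3 (2 equiv), acetone, 56 °C, 6 h
Reagents that add atoms: none
Why: Williamson ether synthesis (SN2): K2CO3 deprotonates the acidic 7-OH and the phenoxide displaces the primary allylic bromide at C1' with the E-alkene untouched; no stereocenter is formed.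

**Step 2**
Reactants: 3 7-{[(2E)-3,7-dimethylocta-2,6-dien-1-yl]oxy}-6,8-dimethoxy-2H-chromen-2-one
Product: 5 7-{[(2E,5E)-7-hydroxy-3,7-dimethylocta-2,5-dien-1-yl]oxy}-6,8-dimethoxy-2H-chromen-2-one, via β-hydroxy selenide 4 (not isolated)
Conditions: (PhSe)2 (10 mol%), 2,4,6-tris(4-methoxyphenyl)pyrylium tetrafluoroborate (5 mol%), H2O (20 equiv), air, MeCN, 465 nm LEDs, 23 °C
Reagents that add atoms: water, O
Why: Proposed new method: photoaerobic selenium-π-acid allylic hydroxylation with water as the nucleophile on a prenyl-type trisubstituted alkene. The excited pyrylium oxidises (PhSe)2 to a PhSe+ equivalent that adds to the more electron-rich 6',7'-alkene (the 2',3'-alkene is deactivated by the allylic aryloxy group); water opens the seleniranium ion at the tertiary carbon to give 4, whose PhSe group comes from the catalyst; a second oxidation at selenium, with O2 as terminal oxidant, triggers elimination toward C5', the only carbon with β-hydrogens because C7' is quaternary, giving the E-alkene and returning the selenium catalyst. The closest known reaction types are dual photoredox/selenium-π-acid aerobic allylic acyloxylation of alkenes and the stoichiometric hydroxyselenation–selenoxide elimination of trisubstituted alkenes. No stereocenter remains, since C6' of 4 is racemic and becomes sp2.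

**Step 3**
Reactants: 5 7-{[(2E,5E)-7-hydroxy-3,7-dimethylocta-2,5-dien-1-yl]oxy}-6,8-dimethoxy-2H-chromen-2-one
Product: 6 7-{[(2R,3R)-3-[(2E)-4-hydroxy-4-methylpent-2-en-1-yl]-3-methyloxiran-2-yl]methoxy}-6,8-dimethoxy-2H-chromen-2-one
Conditions: D-fructose-derived Shi ketone (30 mol%), Oxone (2KHSO5·KHSO4·K2SO4; 1.4 equiv KHSO5), K2CO3, Bu4NHSO4 (4 mol%), MeCN–CH2(OMe)2 (1:2)/aq. Na2B4O7 (0.05 M), pH 10.5, 0 °C, 2 h; aq. NaH2PO4 work-up
Reagents that add atoms: potassium peroxymonosulfate, [K+].[O-]S(=O)(=O)OO
Why: Shi asymmetric epoxidation: the chiral dioxirane formed from the D-fructose-derived ketone and KHSO5 transfers oxygen through a spiro transition state to the face of the E-trisubstituted 2',3'-alkene that gives the (2'R,3'R)-oxirane, the same sense as its (R,R)-epoxides of other E-trisubstituted alkenes. Both stereocenters are set in this one step, with the E geometry carried into the trans relation of CH2OAr and the C4' chain. The hindered trans-disubstituted 5',6'-alkene next to the quaternary carbinol and the electron-poor coumarin C3=C4 bond should react much more slowly.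

**Compound list**
1 | isofraxidin (7-hydroxy-6,8-dimethoxy-2H-chromen-2-one) | COc1cc2ccc(=O)oc2c(OC)c1O | starting material
2 | geranyl bromide ((2E)-1-bromo-3,7-dimethylocta-2,6-diene) | CC(C)=CCC/C(C)=C/CBr | starting material
3 | 7-{[(2E)-3,7-dimethylocta-2,6-dien-1-yl]oxy}-6,8-dimethoxy-2H-chromen-2-one | COc1cc2ccc(=O)oc2c(OC)c1OC/C=C(\C)CCC=C(C)C | intermediate
4 | 7-{[(2E)-7-hydroxy-3,7-dimethyl-6-(phenylselanyl)oct-2-en-1-yl]oxy}-6,8-dimethoxy-2H-chromen-2-one (racemic at C6', not isolated) | COc1cc2ccc(=O)oc2c(OC)c1OC/C=C(\C)CCC([Se]c1ccccc1)C(C)(C)O | intermediate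
5 | 7-{[(2E,5E)-7-hydroxy-3,7-dimethylocta-2,5-dien-1-yl]oxy}-6,8-dimethoxy-2H-chromen-2-one | COc1cc2ccc(=O)oc2c(OC)c1OC/C=C(\C)C/C=C/C(C)(C)O | intermediate
6 | 7-{[(2R,3R)-3-[(2E)-4-hydroxy-4-methylpent-2-en-1-yl]-3-methyloxiran-2-yl]methoxy}-6,8-dimethoxy-2H-chromen-2-one | COc1cc2ccc(=O)oc2c(OC)c1OC[C@H]1O[C@]1(C)C/C=C/C(C)(C)O | target

**Totals**
Total step count: 3. Longest linear sequence: 3 steps (1 to 3 to 5 to 6).

**Steps most likely to fail, with fallbacks**

Step 2 (the proposed new method). The risks are that water does not compete as nucleophile under the photoaerobic conditions, that the electron-rich arene or the 2',3'-alkene is selenated, or that the tertiary allylic alcohol ionises. The fallback is known chemistry; it sets out from 3 and comes back at 5. Compound 3 is photo-oxygenated (O2, tetraphenylporphyrin sensitiser, visible light, CH2Cl2, 0 °C). Singlet oxygen reacts in a Schenck ene reaction at the electron-rich 6',7'-alkene and gives the tertiary allylic hydroperoxide 7-{[(2E,5E)-7-hydroperoxy-3,7-dimethylocta-2,5-dien-1-yl]oxy}-6,8-dimethoxy-2H-chromen-2-one F1, together with roughly an equal amount of a separable regioisomer. PPh3 is added to the same flask to reduce the O–O bond, and 5 is isolated by chromatography.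

Step 3. The risks are epoxidation at the 5',6'-alkene helped by its neighbouring OH, an enantiomeric excess below about 90% on an allylic aryl ether, and partial lactone opening at pH 10.5 (the NaH2PO4 work-up is meant to reclose it). The fallback sets out from 1 and comes back at 6; it installs the oxirane before the 5',6'-alkene exists. Geraniol is epoxidised at its 2,3-alkene under hydroxyl-directed aspartyl-peptide peracid catalysis (peptide in the hand that gives the 2R,3R series, diisopropylcarbodiimide, aq. H2O2, CH2Cl2, 4 °C), where the free allylic OH steers the peracid away from the 6,7-alkene. This gives [(2R,3R)-3-methyl-3-(4-methylpent-3-en-1-yl)oxiran-2-yl]methanol F2. Mitsunobu coupling of that alcohol with 1 (PPh3, diisopropyl azodicarboxylate, THF, 0 to 23 °C) takes place at the primary carbon, leaves both stereocenters alone, and gives 6,8-dimethoxy-7-{[(2R,3R)-3-methyl-3-(4-methylpent-3-en-1-yl)oxiran-2-yl]methoxy}-2H-chromen-2-one F3. Schenck ene photo-oxygenation of the remaining 6',7'-alkene (O2, tetraphenylporphyrin, visible light, CH2Cl2, 0 °C) gives 7-{[(2R,3R)-3-[(2E)-4-hydroperoxy-4-methylpent-2-en-1-yl]-3-methyloxiran-2-yl]methoxy}-6,8-dimethoxy-2H-chromen-2-one F4, which PPh3 reduces to 6 after separation from the regioisomer.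

Step 1. The risk is slow or incomplete alkylation of the phenol, which is flanked by two methoxy groups, or loss of geranyl bromide by elimination or hydrolysis. The fallback sets out from 1 and comes back at 3: Mitsunobu etherification of 1 with geraniol (PPh3, diisopropyl azodicarboxylate, THF, 0 to 23 °C) activates the alcohol instead of using the halide. It makes no compound outside the compound list (entry F0).

**Further compounds**
F0 | step 1 | none | none
F1 | step 2 | 7-{[(2E,5E)-7-hydroperoxy-3,7-dimethylocta-2,5-dien-1-yl]oxy}-6,8-dimethoxy-2H-chromen-2-one | COc1cc2ccc(=O)oc2c(OC)c1OC/C=C(\C)C/C=C/C(C)(C)OO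
F2 | step 3 | [(2R,3R)-3-methyl-3-(4-methylpent-3-en-1-yl)oxiran-2-yl]methanol | OC[C@H]1O[C@]1(C)CCC=C(C)C
F3 | step 3 | 6,8-dimethoxy-7-{[(2R,3R)-3-methyl-3-(4-methylpent-3-en-1-yl)oxiran-2-yl]methoxy}-2H-chromen-2-one | COc1cc2ccc(=O)oc2c(OC)c1OC[C@H]1O[C@]1(C)CCC=C(C)C
F4 | step 3 | 7-{[(2R,3R)-3-[(2E)-4-hydroperoxy-4-methylpent-2-en-1-yl]-3-methyloxiran-2-yl]methoxy}-6,8-dimethoxy-2H-chromen-2-one | COc1cc2ccc(=O)oc2c(OC)c1OC[C@H]1O[C@]1(C)C/C=C/C(C)(C)OO
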